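**Retrosynthetic overview**
1. Target 16 ⇒ diaryl ether benzoic acid 10 + α-oxo sulfoxonium ylide 14. The C4–C4a bond is made by carboxylate-directed ortho C–H functionalisation with an α-oxo rhodium carbene (an α-acyl cation, i.e. enolonium, equivalent), followed by cyclodehydration. The pyranone is the only ring built and it is formed last.
2. 14 ⇒ hexanoyl chloride 11 + trimethylsulfoxonium iodide 12.
3. 10 ⇒ nitrile aldehyde 5 by Baeyer–Villiger unmasking of the formyl group as the ring B phenol, nitrile hydrolysis and O-debenzylation.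
4. 5 ⇒ salicylaldehyde 3 + fluoronitrile 4 (SNAr diaryl ether). The formyl group is a masked hydroxyl, so the two catechol oxygens of ring B never compete.
5. 3 ⇒ bromosalicylaldehyde 1 + pentylboronic acid 2 (alkyl Suzuki coupling). Both benzene rings are bought.

Assumption: the target has no stereocentre (it is achiral), so no stereocontrol is needed and the route gives the single compound drawn.

Ring A is the benzo ring of the isocoumarin; ring B is the methoxy-pentyl-phenoxy ring.

**Route**

Step 1
Reactants: 1 3-bromo-2-hydroxy-5-methoxybenzaldehyde; 2 pentylboronic acid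
Product: 3 2-hydroxy-5-methoxy-3-pentylbenzaldehyde
Conditions: Pd(OAc)2 (3 mol %), SPhos (6 mol %), K3PO4 (3 equiv), toluene/H2O 10:1, 100 °C
Reagents that add atoms: none
Why: Suzuki–Miyaura sp2–sp3 coupling, in which zerovalent palladium inserts into the C–Br bond, the phosphate-activated alkylboronate transmetalates, and the bulky biarylphosphine makes reductive elimination faster than β-hydride elimination; the free phenol and the aldehyde are tolerated.

Step 2
Reactants: 3 2-hydroxy-5-methoxy-3-pentylbenzaldehyde; 4 4-(benzyloxy)-2-fluorobenzonitrile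
Product: 5 4-(benzyloxy)-2-(2-formyl-4-methoxy-6-pentylphenoxy)benzonitrile
Conditions: K2CO3 (2 equiv), DMF, 110 °C
Reagents that add atoms: none
Why: Nucleophilic aromatic substitution (addition–elimination), in which the ortho nitrile stabilises the Meisenheimer adduct and fluoride is the best leaving group; 3 has only one phenoxide oxygen, so the ether forms at the oxygen flanked by the pentyl group without regiochemical ambiguity.

Step 3
Reactants: 5 4-(benzyloxy)-2-(2-formyl-4-methoxy-6-pentylphenoxy)benzonitrile
Product: 9 4-(benzyloxy)-2-(2-hydroxy-4-methoxy-6-pentylphenoxy)benzoic acid, via aryl formate 6 (not isolated), via phenol nitrile 7 (not isolated), via primary amide 8 (not isolated)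
Conditions: mCPBA (1.3 equiv), CH2Cl2, 0 °C to rt; then 30% H2O2, KOH, DMSO/H2O, rt; then aq. KOH, 110 °C (N2); HCl work-up
Reagents that add atoms: mCPBA, O=C(OO)c1cccc(Cl)c1; hydrogen peroxide, OO; potassium hydroxide, [K+].[OH-]
Why: Baeyer–Villiger (Dakin-type) oxidation with migration of the ortho-aryloxy-substituted aryl group gives the formate, which base cleaves at once; Radziszewski hydration then turns the nitrile into the amide at room temperature, before heating, so that no cyano-activated aryl migration between the two ring B oxygens (Smiles rearrangement) can occur during the final alkaline amide hydrolysis.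

Step 4
Reactants: 9 4-(benzyloxy)-2-(2-hydroxy-4-methoxy-6-pentylphenoxy)benzoic acid
Product: 10 4-hydroxy-2-(2-hydroxy-4-methoxy-6-pentylphenoxy)benzoic acid
Conditions: H2 (1 atm), 10% Pd/C, EtOAc/MeOH, rt
Reagents that add atoms: none
Why: Catalytic hydrogenolysis of the aryl benzyl ether, done at this stage because nothing else is reducible (the diaryl ether, methyl ether and acid are inert and there is no alkene yet).

Step 5
Reactants: 11 hexanoyl chloride; 12 trimethylsulfoxonium iodide
Product: 14 1-[dimethyl(oxo)-λ6-sulfanylidene]heptan-2-one, via dimethylsulfoxonium methylide 13 (not isolated)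
Conditions: 12 (3 equiv), KOtBu (3 equiv), THF, reflux, 2 h; then 11, 0 °C to rt
Reagents that add atoms: none
Why: C-acylation of the Corey–Chaykovsky sulfoxonium methylide by the acid chloride, after which further base deprotonates the acylsulfoxonium salt to the bench-stable carbonyl-stabilised ylide.

Step 6
Reactants: 10 4-hydroxy-2-(2-hydroxy-4-methoxy-6-pentylphenoxy)benzoic acid; 14 1-[dimethyl(oxo)-λ6-sulfanylidene]heptan-2-one
Product: 16 6-hydroxy-8-(2-hydroxy-4-methoxy-6-pentylphenoxy)-3-pentyl-1H-isochromen-1-one, via keto acid 15 (not isolated)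
Conditions: [Cp*RhCl2]2 (4 mol %), AgSbF6 (16 mol %), NaOAc (30 mol %), HFIP, 80 °C
Reagents that add atoms: none
Why: Carboxylate-directed C–H acylmethylation/annulation of a benzoic acid with a sulfoxonium ylide, in which trivalent rhodium metalates the only free ortho C–H, the ylide loses DMSO on the metal to give an α-oxo carbene that acts as an α-acyl cation (enolonium) equivalent so the normally nucleophilic ketone α-carbon is joined to the nucleophilic aryl–rhodium carbon by migratory insertion, and protodemetalation and cyclodehydration of the keto acid then close the pyranone.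

**Compound list**
1 | 3-bromo-2-hydroxy-5-methoxybenzaldehyde | COc1cc(Br)c(O)c(C=O)c1 | starting material
2 | pentylboronic acid | CCCCCB(O)O | starting material
3 | 2-hydroxy-5-methoxy-3-pentylbenzaldehyde | CCCCCc1cc(OC)cc(C=O)c1O | intermediate
4 | 4-(benzyloxy)-2-fluorobenzonitrile | N#Cc1ccc(OCc2ccccc2)cc1F | starting material
5 | 4-(benzyloxy)-2-(2-formyl-4-methoxy-6-pentylphenoxy)benzonitrile | CCCCCc1cc(OC)cc(C=O)c1Oc1cc(OCc2ccccc2)ccc1C#N | intermediate
6 | 2-[5-(benzyloxy)-2-cyanophenoxy]-5-methoxy-3-pentylphenyl formate | CCCCCc1cc(OC)cc(OC=O)c1Oc1cc(OCc2ccccc2)ccc1C#N | intermediate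
7 | 4-(benzyloxy)-2-(2-hydroxy-4-methoxy-6-pentylphenoxy)benzonitrile | CCCCCc1cc(OC)cc(O)c1Oc1cc(OCc2ccccc2)ccc1C#N | intermediate
8 | 4-(benzyloxy)-2-(2-hydroxy-4-methoxy-6-pentylphenoxy)benzamide | CCCCCc1cc(OC)cc(O)c1Oc1cc(OCc2ccccc2)ccc1C(N)=O | intermediate
9 | 4-(benzyloxy)-2-(2-hydroxy-4-methoxy-6-pentylphenoxy)benzoic acid | CCCCCc1cc(OC)cc(O)c1Oc1cc(OCc2ccccc2)ccc1C(=O)O | intermediate
10 | 4-hydroxy-2-(2-hydroxy-4-methoxy-6-pentylphenoxy)benzoic acid | CCCCCc1cc(OC)cc(O)c1Oc1cc(O)ccc1C(=O)O | intermediate
11 | hexanoyl chloride | CCCCCC(=O)Cl | starting material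
12 | trimethylsulfoxonium iodide | C[S+](C)(C)=O.[I-] | starting material
13 | dimethylsulfoxonium methylide | [CH2-][S+](C)(C)=O | intermediate
14 | 1-[dimethyl(oxo)-λ6-sulfanylidene]heptan-2-one | CCCCCC(=O)C=S(C)(C)=O | intermediate
15 | 4-hydroxy-2-(2-hydroxy-4-methoxy-6-pentylphenoxy)-6-(2-oxoheptyl)benzoic acid | CCCCCC(=O)Cc1cc(O)cc(Oc2c(O)cc(OC)cc2CCCCC)c1C(=O)O | intermediate
16 | 6-hydroxy-8-(2-hydroxy-4-methoxy-6-pentylphenoxy)-3-pentyl-1H-isochromen-1-one | CCCCCc1cc2cc(O)cc(Oc3c(O)cc(OC)cc3CCCCC)c2c(=O)o1 | target

**Step count and risks**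

Total step count: 6. Longest linear sequence: 5 (steps 1, 2, 3, 4, 6); step 5 is a one-step side branch.

Steps most likely to fail:

Step 6. The carbene annulation is run on an unprotected, electron-rich acid with an aliphatic ylide. The acid or a phenol may be O-alkylated by the protonated ylide, the keto acid 15 may not close fully, and the hydroxybenzoic acid may decarboxylate. The fallback sets out from 10 and comes back at 16. It is an oxidative annulation of 10 with hept-1-en-2-yl acetate F1, which is made from hept-1-yne and acetic acid by Markovnikov addition with [Ru(p-cymene)Cl2]2, tri(2-furyl)phosphine and Na2CO3. With [Cp*RhCl2]2 and Cu(OAc)2 in toluene at 110 °C, carboxylate-directed oxidative alkenylation is followed by lactonisation with loss of acetic acid. This replaces the carbene insertion by a Heck-type olefination.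

Step 3. Three things can go wrong in the telescoped sequence: hydride instead of aryl migration in the peracid stage, slow hydrolysis of the hindered amide, and aryl migration between the ring B oxygens if nitrile survives into hot base. The fallback sets out from 5 and comes back at 10. Compound 5 is oxidised with mCPBA and the formate 6 is cleaved with K2CO3 in MeOH, and phenol nitrile 7 is isolated. It is benzylated (BnBr, K2CO3, DMF) to 4-(benzyloxy)-2-[2-(benzyloxy)-4-methoxy-6-pentylphenoxy]benzonitrile F2, which has no free phenoxide. The nitrile is hydrolysed (KOH, ethylene glycol/H2O, 150 °C) to 4-(benzyloxy)-2-[2-(benzyloxy)-4-methoxy-6-pentylphenoxy]benzoic acid F3. Hydrogenolysis (H2, 10% Pd/C) removes both benzyl groups and gives 10.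

Step 2. The phenoxide of 3 is hindered on both sides and weakened by the ortho formyl group, so the SNAr may stall. The fallback sets out from 3 and comes back at 9. It is a copper-catalysed Ullmann coupling (CuI, picolinic acid, K3PO4, DMSO, 90 °C) of 3 with methyl 4-(benzyloxy)-2-bromobenzoate F4, made from commercial methyl 2-bromo-4-hydroxybenzoate and benzyl bromide. This gives methyl 4-(benzyloxy)-2-(2-formyl-4-methoxy-6-pentylphenoxy)benzoate F5. mCPBA converts F5 into methyl 4-(benzyloxy)-2-[2-(formyloxy)-4-methoxy-6-pentylphenoxy]benzoate F6. LiOH in THF/H2O at rt cleaves the formate and the methyl ester to give 9, with no nitrile to hydrolyse.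

Further compounds
F1 | step 6 | hept-1-en-2-yl acetate | CCCCCC(=C)OC(C)=O
F2 | step 3 | 4-(benzyloxy)-2-[2-(benzyloxy)-4-methoxy-6-pentylphenoxy]benzonitrile | CCCCCc1cc(OC)cc(OCc2ccccc2)c1Oc1cc(OCc2ccccc2)ccc1C#N
F3 | step 3 | 4-(benzyloxy)-2-[2-(benzyloxy)-4-methoxy-6-pentylphenoxy]benzoic acid | CCCCCc1cc(OC)cc(OCc2ccccc2)c1Oc1cc(OCc2ccccc2)ccc1C(=O)O
F4 | step 2 | methyl 4-(benzyloxy)-2-bromobenzoate | COC(=O)c1ccc(OCc2ccccc2)cc1Br
F5 | step 2 | methyl 4-(benzyloxy)-2-(2-formyl-4-methoxy-6-pentylphenoxy)benzoate | CCCCCc1cc(OC)cc(C=O)c1Oc1cc(OCc2ccccc2)ccc1C(=O)OC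
F6 | step 2 | methyl 4-(benzyloxy)-2-[2-(formyloxy)-4-methoxy-6-pentylphenoxy]benzoate | CCCCCc1cc(OC)cc(OC=O)c1Oc1cc(OCc2ccccc2)ccc1C(=O)OC
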